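**Retrosynthetic overview**
1. Target 18 ← lactone 16 by carbonyl methylenation at C2; 16 ← oxidation of the C2 methylene of the fully halogenated oxane 15.
2. Cyclohexane Br/Cl of 15 ← ring alkene of 12: trans-diaxial chlorohydrin, tertiary bromide, then thermal diaxial → diequatorial interchange of the two halogens.
3. C5–Br and the second C6 methyl of 12 ← cyclic enol ether 10 (bromo-methoxylation, then methyl for methoxy).
4. Key disconnection C5–C6: the oxane is closed from acetate 8 by a titanium-alkylidene olefinic-ester cyclisation. The enabling feature is that O1 sits between C2 and the quaternary C6, and C6 carries only O1, methyl and C5. C6 can therefore be the carbonyl carbon of an acetate on O1, and C5 the inner carbon of an allyl group on C3; the tether O1–C2–C3–C4 gives a six-membered ring.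
5. 8 ← (S)-limonene by C10 hydroxylation, Sharpless epoxidation (sets C3) and vinyl cuprate opening. Ring order: cyclohexene (from limonene) first, oxane second (step 5).

Key step: step 5

Remark: locants are those of the target throughout: oxane O1, C2–C6; cyclohexyl C1′ (bonded to C3), C3′ (CHBr in the target), C4′ (CCl(CH3) in the target).

Step 1
Reactants: 1 (S)-limonene
Product: 4 2-[(1S)-4-methylcyclohex-3-en-1-yl]prop-2-en-1-ol, via 10-lithiolimonene 2 (not isolated), via allylboronate 3 (not isolated)
Conditions: n-BuLi, TMEDA, hexane, 25 °C; B(OMe)3, THF, −78 °C; then H2O2, NaOH, 0 °C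
Reagents that add atoms: hydrogen peroxide OO
Why: Allylic metalation of the isopropenyl methyl group by n-BuLi·TMEDA, borylation of the symmetric 2-substituted allyllithium and alkaline peroxide oxidation of the C–B bond (metalation–borylation–oxidation) give the primary allylic alcohol; the ring stereocentre (future C1′) is not involved.

Step 2
Reactants: 4 2-[(1S)-4-methylcyclohex-3-en-1-yl]prop-2-en-1-ol
Product: 5 [(2R)-2-[(1S)-4-methylcyclohex-3-en-1-yl]oxiran-2-yl]methanol
Conditions: Ti(OiPr)4 (cat.), D-(−)-diisopropyl tartrate (cat.), t-BuOOH, 4 Å MS, CH2Cl2, −20 °C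
Reagents that add atoms: tert-butyl hydroperoxide CC(C)(C)OO
Why: Sharpless asymmetric epoxidation of a 2-substituted allylic alcohol, in which the titanium–tartrate catalyst and not the remote C1′ centre selects the face; D-(−)-tartrate should give the (2R)-epoxide (the sense in which it gives (R)-2-methylglycidol from 2-methylprop-2-en-1-ol), which sets the future C3, and the ring alkene has no allylic hydroxyl and is left alone.

Step 3
Reactants: 5 [(2R)-2-[(1S)-4-methylcyclohex-3-en-1-yl]oxiran-2-yl]methanol
Product: 6 (2R)-2-[(1S)-4-methylcyclohex-3-en-1-yl]pent-4-ene-1,2-diol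
Conditions: CH2=CHMgBr (excess), CuI (cat.), THF, −40 → 0 °C; aq. NH4Cl
Reagents that add atoms: vinylmagnesium bromide C=C[Mg]Br
Why: Copper-catalysed Grignard opening of the epoxide (SN2) at its unsubstituted CH2 carbon installs the allyl group and frees the tertiary alcohol without breaking the C3–O bond, so the configuration is kept; Payne equilibration of this 2,2-disubstituted epoxy alcohol only regenerates the same compound.

Step 4
Reactants: 6 (2R)-2-[(1S)-4-methylcyclohex-3-en-1-yl]pent-4-ene-1,2-diol
Product: 8 (2R)-2-[(1S)-4-methylcyclohex-3-en-1-yl]-2-[(triethylsilyl)oxy]pent-4-en-1-yl acetate, via monoacetate 7 (not isolated)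
Conditions: Ac2O, Et3N, DMAP (cat.), CH2Cl2, 0 °C; then Et3SiOTf, 2,6-lutidine, −78 → 0 °C
Reagents that add atoms: acetic anhydride CC(=O)OC(C)=O; triethylsilyl trifluoromethanesulfonate CC[Si](CC)(CC)OS(=O)(=O)C(F)(F)F
Why: Selective acylation of the primary hydroxyl (the tertiary one is inert to Ac2O/DMAP at 0 °C), then silyl ether formation at the tertiary alcohol with the silyl triflate in the same flask; no stereocentre is affected.

Step 5
Reactants: 8 (2R)-2-[(1S)-4-methylcyclohex-3-en-1-yl]-2-[(triethylsilyl)oxy]pent-4-en-1-yl acetate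
Product: 10 triethyl{[(3R)-6-methyl-3-[(1S)-4-methylcyclohex-3-en-1-yl]-3,4-dihydro-2H-pyran-3-yl]oxy}silane, via isopropenyl ether 9 (not isolated)
Conditions: Cp2Ti(μ-Cl)(μ-CH2)AlMe2 (Tebbe reagent, 4 equiv), pyridine (cat.), THF, −40 → 25 °C, then 65 °C
Reagents that add atoms: none
Why: Tebbe methylenation converts the acetate of 8 into isopropenyl ether 9; a further equivalent of Cp2Ti=CH2 exchanges with the terminal allyl alkene ([2+2]/retro-[2+2]) to a titanium alkylidene at C5, which adds across the enol ether C=C and expels Cp2Ti=CH2 through a titanacyclobutane, so that the acetate carbonyl carbon becomes C6, its methyl the first C6 methyl, and C5=C6 closes the ring. The closest known reaction type is the titanium-alkylidene cyclisation of olefinic esters to cyclic enol ethers (tandem carbonyl methylenation–ring-closing enol ether/olefin metathesis). The oxane ring is closed by ring-closing metathesis with loss of ethene, both C5 and C6 lying inside the six-membered ring, and the quaternary C3 favours the cyclising conformer (Thorpe–Ingold effect). No stereocentre is created and C3 and C1′ are not touched. The step needs chemoselectivity for the ester carbonyl and the monosubstituted alkene over the trisubstituted ring alkene, and tolerance of the tertiary oxygen; the first is secured by the inertness of trisubstituted alkenes towards Cp2Ti=CH2 and by the absence of any unstrained ring that metathesis at the cyclohexene could give, the second by the triethylsilyl ether.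

Step 6
Reactants: 10 triethyl{[(3R)-6-methyl-3-[(1S)-4-methylcyclohex-3-en-1-yl]-3,4-dihydro-2H-pyran-3-yl]oxy}silane
Product: 11 {[(3R,5R,6R)-5-bromo-6-methoxy-6-methyl-3-[(1S)-4-methylcyclohex-3-en-1-yl]oxan-3-yl]oxy}triethylsilane (Br cis to the silyloxy group, OMe trans to Br)
Conditions: NBS, MeOH, NaHCO3, CH2Cl2, −78 °C
Reagents that add atoms: N-bromosuccinimide O=C1CCC(=O)N1Br; methanol CO
Why: Bromo-alkoxylation of a cyclic enol ether (as in NBS or NIS/alcohol additions to glycals): Br+ adds to C5 and methanol to the C6 oxocarbenium ion trans-diaxially on the half-chair that keeps the cyclohexenyl group pseudo-equatorial and the C3–OSi bond pseudo-axial, so bromine should enter axially on the face of the silyloxy group (the course that turns galactal into talo-configured 2-halo glycosides) and set C5 as R; the enol ether is far more nucleophilic than the ring alkene.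

Step 7
Reactants: 11 {[(3R,5R,6R)-5-bromo-6-methoxy-6-methyl-3-[(1S)-4-methylcyclohex-3-en-1-yl]oxan-3-yl]oxy}triethylsilane
Product: 12 {[(3R,5R)-5-bromo-6,6-dimethyl-3-[(1S)-4-methylcyclohex-3-en-1-yl]oxan-3-yl]oxy}triethylsilane
Conditions: AlMe3, CH2Cl2, −78 → 0 °C
Reagents that add atoms: trimethylaluminium C[Al](C)C
Why: Lewis-acid-mediated substitution at a ketal carbon (organoaluminium C-glycosylation type): AlMe3 ionises the axial methoxy group, which is anti to the C5 bromine, and transfers methyl to the C6 oxocarbenium ion; C6 becomes the gem-dimethyl carbon and C5 is not touched.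

Step 8
Reactants: 12 {[(3R,5R)-5-bromo-6,6-dimethyl-3-[(1S)-4-methylcyclohex-3-en-1-yl]oxan-3-yl]oxy}triethylsilane
Product: 13 (1R,2R,4S)-4-[(3R,5R)-5-bromo-6,6-dimethyl-3-[(triethylsilyl)oxy]oxan-3-yl]-2-chloro-1-methylcyclohexan-1-ol (C3′–Cl trans and C4′–OH cis to the oxanyl group, both axial)
Conditions: trichloroisocyanuric acid, acetone/H2O, 0 °C
Reagents that add atoms: trichloroisocyanuric acid O=C1N(Cl)C(=O)N(Cl)C(=O)N1Cl; water O
Why: Chlorohydrin formation (electrophilic chlorination, then hydration): Cl+ adds to C3′ on the face trans to the equatorial C1′ substituent and water opens the chloronium ion at the tertiary C4′, the one pathway that is both Markovnikov and trans-diaxial (Fürst–Plattner rule), as in the NBS/H2O addition to limonene.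

Step 9
Reactants: 13 (1R,2R,4S)-4-[(3R,5R)-5-bromo-6,6-dimethyl-3-[(triethylsilyl)oxy]oxan-3-yl]-2-chloro-1-methylcyclohexan-1-ol
Product: 14 {[(3R,5R)-5-bromo-3-[(1S,3R,4R)-4-bromo-3-chloro-4-methylcyclohexyl]-6,6-dimethyloxan-3-yl]oxy}triethylsilane (tertiary Br and secondary Cl trans-diaxial)
Conditions: Me3SiBr, CH2Cl2, −40 → 0 °C
Reagents that add atoms: bromotrimethylsilane C[Si](C)(C)Br
Why: SN1 substitution of the tertiary alcohol with neighbouring-group participation by the antiperiplanar chlorine (chloronium ion), bromide re-entering axially at C4′ with overall retention; the hindered silyl ether should survive at low temperature.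

Step 10
Reactants: 14 {[(3R,5R)-5-bromo-3-[(1S,3R,4R)-4-bromo-3-chloro-4-methylcyclohexyl]-6,6-dimethyloxan-3-yl]oxy}triethylsilane
Product: 15 {[(3R,5R)-5-bromo-3-[(1S,3S,4S)-3-bromo-4-chloro-4-methylcyclohexyl]-6,6-dimethyloxan-3-yl]oxy}triethylsilane
Conditions: MeCN, 80 °C, sealed tube, dark; chromatography, recovered 14 resubmitted
Reagents that add atoms: none
Why: Thermal diaxial → diequatorial 1,2-interchange of vicinal halogens (dyotropic rearrangement through a halonium/halide ion pair, known for trans-diaxial dihalides such as 5α,6β-dibromocholestane): bromine moves from C4′ to C3′ on the face cis to the oxanyl group and chlorine from C3′ to C4′ on the other face, each with inversion, which sets C3′ (S) and C4′ (S); it is an equilibrium, helped on the product side by the polar solvent and by the tertiary C–Cl/secondary C–Br pairing.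

Step 11
Reactants: 15 {[(3R,5R)-5-bromo-3-[(1S,3S,4S)-3-bromo-4-chloro-4-methylcyclohexyl]-6,6-dimethyloxan-3-yl]oxy}triethylsilane
Product: 16 (3R,5R)-5-bromo-3-[(1S,3S,4S)-3-bromo-4-chloro-4-methylcyclohexyl]-6,6-dimethyl-3-[(triethylsilyl)oxy]oxan-2-one
Conditions: RuCl3 (cat.), NaIO4, CCl4/MeCN/H2O, 25 °C
Reagents that add atoms: sodium periodate [Na+].[O-]I(=O)(=O)=O
Why: Ruthenium tetroxide oxidation of a cyclic ether to the lactone: C2 is the only carbon next to O1 that bears hydrogen (C6 is quaternary), no alkene remains, and no stereocentre is touched.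

Step 12
Reactants: 16 (3R,5R)-5-bromo-3-[(1S,3S,4S)-3-bromo-4-chloro-4-methylcyclohexyl]-6,6-dimethyl-3-[(triethylsilyl)oxy]oxan-2-one
Product: 17 {[(3R,5R)-5-bromo-3-[(1S,3S,4S)-3-bromo-4-chloro-4-methylcyclohexyl]-6,6-dimethyl-2-methylideneoxan-3-yl]oxy}triethylsilane
Conditions: Cp2TiMe2, toluene, 70 °C, dark
Reagents that add atoms: dimethyltitanocene C[Ti](C)(C1C=CC=C1)C1C=CC=C1
Why: Petasis methylenation (Cp2Ti=CH2, carbonyl olefination through an oxatitanacyclobutane) converts the lactone carbonyl into the exocyclic enol ether without acid or strong base, so the alkyl halides and the silyl ether should be tolerated.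

Step 13
Reactants: 17 {[(3R,5R)-5-bromo-3-[(1S,3S,4S)-3-bromo-4-chloro-4-methylcyclohexyl]-6,6-dimethyl-2-methylideneoxan-3-yl]oxy}triethylsilane
Product: 18 (3R,5R)-5-bromo-3-[(1S,3S,4S)-3-bromo-4-chloro-4-methylcyclohexyl]-6,6-dimethyl-2-methylideneoxan-3-ol
Conditions: Bu4NF, THF, 0 °C
Reagents that add atoms: none
Why: Fluoride-induced desilylation (Si–F bond formation) under acid-free conditions frees the tertiary alcohol and preserves the acid-sensitive enol ether.

**Compound list**
1 | (S)-limonene, (4S)-1-methyl-4-(prop-1-en-2-yl)cyclohex-1-ene | C=C(C)[C@H]1CCC(C)=CC1 | starting material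
2 | 10-lithiolimonene | [Li]CC(=C)[C@H]1CCC(C)=CC1 | intermediate (not isolated)
3 | dimethyl {2-[(1S)-4-methylcyclohex-3-en-1-yl]prop-2-en-1-yl}boronate | COB(OC)CC(=C)[C@H]1CCC(C)=CC1 | intermediate (not isolated)
4 | 2-[(1S)-4-methylcyclohex-3-en-1-yl]prop-2-en-1-ol | OCC(=C)[C@H]1CCC(C)=CC1 | intermediate
5 | [(2R)-2-[(1S)-4-methylcyclohex-3-en-1-yl]oxiran-2-yl]methanol | OC[C@@]1(CO1)[C@H]1CCC(C)=CC1 | intermediate
6 | (2R)-2-[(1S)-4-methylcyclohex-3-en-1-yl]pent-4-ene-1,2-diol | OC[C@@](O)(CC=C)[C@H]1CCC(C)=CC1 | intermediate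
7 | (2R)-2-hydroxy-2-[(1S)-4-methylcyclohex-3-en-1-yl]pent-4-en-1-yl acetate | CC(=O)OC[C@@](O)(CC=C)[C@H]1CCC(C)=CC1 | intermediate (not isolated)
8 | (2R)-2-[(1S)-4-methylcyclohex-3-en-1-yl]-2-[(triethylsilyl)oxy]pent-4-en-1-yl acetate | CC(=O)OC[C@@](O[Si](CC)(CC)CC)(CC=C)[C@H]1CCC(C)=CC1 | intermediate
9 | triethyl{[(4R)-4-[(1S)-4-methylcyclohex-3-en-1-yl]-5-(prop-1-en-2-yloxy)pent-1-en-4-yl]oxy}silane | C=C(C)OC[C@@](O[Si](CC)(CC)CC)(CC=C)[C@H]1CCC(C)=CC1 | intermediate (not isolated)
10 | triethyl{[(3R)-6-methyl-3-[(1S)-4-methylcyclohex-3-en-1-yl]-3,4-dihydro-2H-pyran-3-yl]oxy}silane | CC1=CC[C@](O[Si](CC)(CC)CC)(CO1)[C@H]1CCC(C)=CC1 | intermediate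
11 | {[(3R,5R,6R)-5-bromo-6-methoxy-6-methyl-3-[(1S)-4-methylcyclohex-3-en-1-yl]oxan-3-yl]oxy}triethylsilane | CO[C@]1(C)OC[C@@](O[Si](CC)(CC)CC)(C[C@H]1Br)[C@H]1CCC(C)=CC1 | intermediate
12 | {[(3R,5R)-5-bromo-6,6-dimethyl-3-[(1S)-4-methylcyclohex-3-en-1-yl]oxan-3-yl]oxy}triethylsilane | CC1(C)OC[C@@](O[Si](CC)(CC)CC)(C[C@H]1Br)[C@H]1CCC(C)=CC1 | intermediate
13 | (1R,2R,4S)-4-[(3R,5R)-5-bromo-6,6-dimethyl-3-[(triethylsilyl)oxy]oxan-3-yl]-2-chloro-1-methylcyclohexan-1-ol | CC1(C)OC[C@@](O[Si](CC)(CC)CC)(C[C@H]1Br)[C@H]1CC[C@@](C)(O)[C@H](Cl)C1 | intermediate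
14 | {[(3R,5R)-5-bromo-3-[(1S,3R,4R)-4-bromo-3-chloro-4-methylcyclohexyl]-6,6-dimethyloxan-3-yl]oxy}triethylsilane | CC1(C)OC[C@@](O[Si](CC)(CC)CC)(C[C@H]1Br)[C@H]1CC[C@@](C)(Br)[C@H](Cl)C1 | intermediate
15 | {[(3R,5R)-5-bromo-3-[(1S,3S,4S)-3-bromo-4-chloro-4-methylcyclohexyl]-6,6-dimethyloxan-3-yl]oxy}triethylsilane | CC1(C)OC[C@@](O[Si](CC)(CC)CC)(C[C@H]1Br)[C@H]1CC[C@](C)(Cl)[C@@H](Br)C1 | intermediate
16 | (3R,5R)-5-bromo-3-[(1S,3S,4S)-3-bromo-4-chloro-4-methylcyclohexyl]-6,6-dimethyl-3-[(triethylsilyl)oxy]oxan-2-one | O=C1OC(C)(C)[C@H](Br)C[C@@]1(O[Si](CC)(CC)CC)[C@H]1CC[C@](C)(Cl)[C@@H](Br)C1 | intermediate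
17 | {[(3R,5R)-5-bromo-3-[(1S,3S,4S)-3-bromo-4-chloro-4-methylcyclohexyl]-6,6-dimethyl-2-methylideneoxan-3-yl]oxy}triethylsilane | C=C1OC(C)(C)[C@H](Br)C[C@@]1(O[Si](CC)(CC)CC)[C@H]1CC[C@](C)(Cl)[C@@H](Br)C1 | intermediate
18 | (3R,5R)-5-bromo-3-[(1S,3S,4S)-3-bromo-4-chloro-4-methylcyclohexyl]-6,6-dimethyl-2-methylideneoxan-3-ol | C=C1OC(C)(C)[C@H](Br)C[C@@]1(O)[C@H]1CC[C@](C)(Cl)[C@@H](Br)C1 | target

Total step count: 13. Longest linear sequence: 13 steps from 1.

**Steps most likely to fail**

Step 10. The diaxial ⇌ diequatorial interchange may settle on the side of the diaxial tertiary bromide, or ionisation may leak into elimination. This is the weakest step of the route: simple conformational arguments (axial methyl in 15) favour 14. The fallback sets out from 12 and returns at 15, placing each halogen by a separate inversion. NBS in acetic acid should give the trans-diaxial bromo acetate F1 (Markovnikov, Fürst–Plattner). Heating F1 with LiCl in DMF lets the tertiary acetate displace the antiperiplanar bromide to a cis-fused acetoxonium ion, which chloride opens at the tertiary C4′ from the opposite face to give the chloro acetate F2. K2CO3/MeOH then gives the diequatorial chlorohydrin F3, Dess–Martin periodinane the α-chloro ketone F4, and LiBH(s-Bu)3 (equatorial hydride delivery) the axial alcohol F5. PPh3/CBr4 replaces the axial hydroxyl by bromide with inversion and gives 15.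

Step 6. Bromine may be delivered to C5 with poor or reversed facial selectivity, entering trans to the silyloxy group. The fallback sets out from 10 and returns at 12, and reverses the order of events at C5 so that a proton, not bromine, takes the preferred face. Br2 at −78 °C gives the 5,6-dibromide F6, and Et3N eliminates HBr to the 5-bromo enol ether F7. Kinetic protonation of F7 in MeOH (camphorsulfonic acid, −20 °C) should give the bromo ketal F8 (11 together with its epimer at the ketal carbon), which AlMe3 converts to 12.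

Step 5. Ring closure may stall after methylenation, or the acid-sensitive enol ether may be lost under prolonged heating with excess Lewis-acidic titanium/aluminium reagent. The fallback sets out from 8 and returns at 10, and separates the two events. Methylenation with Cp2TiMe2 (toluene, 65 °C) gives 9, which is isolated. The ring is then closed by catalytic enol ether/olefin ring-closing metathesis with Mo(=CHCMe2Ph)(=N-2,6-iPr2C6H3)[OCMe(CF3)2]2 or with second-generation Grubbs catalyst. No new compound is involved.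

Further compounds
F1 | step 10 | (1R,2R,4S)-4-[(3R,5R)-5-bromo-6,6-dimethyl-3-[(triethylsilyl)oxy]oxan-3-yl]-2-bromo-1-methylcyclohexyl acetate (trans-diaxial bromo acetate) | CC1(C)OC[C@@](O[Si](CC)(CC)CC)(C[C@H]1Br)[C@H]1CC[C@@](C)(OC(C)=O)[C@H](Br)C1
F2 | step 10 | trans-diequatorial chloro acetate: C4′–Cl trans, C3′–OAc cis to the oxanyl group | CC1(C)OC[C@@](O[Si](CC)(CC)CC)(C[C@H]1Br)[C@H]1CC[C@](C)(Cl)[C@@H](OC(C)=O)C1
F3 | step 10 | trans-diequatorial chlorohydrin: C4′–Cl trans, C3′–OH cis to the oxanyl group | CC1(C)OC[C@@](O[Si](CC)(CC)CC)(C[C@H]1Br)[C@H]1CC[C@](C)(Cl)[C@@H](O)C1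
F4 | step 10 | α-chloro ketone: C3′ ketone, C4′–Cl trans to the oxanyl group | CC1(C)OC[C@@](O[Si](CC)(CC)CC)(C[C@H]1Br)[C@H]1CC[C@](C)(Cl)C(=O)C1
F5 | step 10 | cis-chlorohydrin with axial C3′–OH trans to the oxanyl group | CC1(C)OC[C@@](O[Si](CC)(CC)CC)(C[C@H]1Br)[C@H]1CC[C@](C)(Cl)[C@H](O)C1
F6 | step 6 | 5,6-dibromo-6-methyl oxane from 10 (C5, C6 configuration not defined) | CC1(Br)OC[C@@](O[Si](CC)(CC)CC)(CC1Br)[C@H]1CCC(C)=CC1
F7 | step 6 | {[(3R)-5-bromo-6-methyl-3-[(1S)-4-methylcyclohex-3-en-1-yl]-3,4-dihydro-2H-pyran-3-yl]oxy}triethylsilane | CC1=C(Br)C[C@](O[Si](CC)(CC)CC)(CO1)[C@H]1CCC(C)=CC1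
F8 | step 6 | bromo ketal, 11 and its epimer at the ketal carbon | COC1(C)OC[C@@](O[Si](CC)(CC)CC)(C[C@H]1Br)[C@H]1CCC(C)=CC1
F0 | step 5 | none | none
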